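**Retrosynthetic overview**
1. The C=CBr2 unit comes from a 5‑methylidene butenolide by two successive Br2‑addition/dehydrobromination cycles, done last.
2. The 4‑bromo‑5‑methylidene butenolide comes from dehydration of a 5‑hydroxy‑5‑methyl butenolide, itself made by singlet‑oxygen oxidation of a 2‑methyl‑3‑bromo‑4‑substituted furan.
3. Ring order: the furan ring is purchased and is converted into the lactone (the only ring operation, step 7); no ring is built de novo.
4. The methyl group is introduced by bromine‑directed lithiation/methylation of the TBS‑protected carbinol, and the acetate by a TBS→Ac exchange at the robust furan stage.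
5. The only stereocentre is set by ketoreductase reduction of 1‑(4‑bromofuran‑3‑yl)butan‑1‑one, made from 3,4‑dibromofuran and the Weinreb amide of butanoic acid.

Assumption: 3,4‑dibromofuran, N‑methoxy‑N‑methylbutanamide and an (R)‑selective ketoreductase screening panel are taken as purchasable; the stereocentre in the target is R, and transient ring stereocentres (12, 13, 15, 17) and the E/Z geometry of 16 are carried as mixtures because they vanish in 18.

**Step 1**
Reactants: 1 3,4‑dibromofuran; 2 N‑methoxy‑N‑methylbutanamide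
Product: 5 1‑(4‑bromofuran‑3‑yl)butan‑1‑one, via 4‑bromo‑3‑furyllithium 3 (not isolated), via lithium hemiaminal adduct 4 (not isolated)
Conditions: n‑BuLi (1.0 equiv), Et2O, −78 °C, 20 min; then 2, −78 → −40 °C; sat. aq NH4Cl
Reagents that add atoms: none
Why: Br/Li exchange on the symmetric dibromide gives a single 3‑furyllithium (kept cold to prevent 3→2 migration), and the Weinreb ketone synthesis stops at the ketone through the chelated tetrahedral adduct; no stereocentre is formed.

**Step 2**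
Reactants: 5 1‑(4‑bromofuran‑3‑yl)butan‑1‑one
Product: 6 (R)‑1‑(4‑bromofuran‑3‑yl)butan‑1‑ol
Conditions: (R)‑selective (anti‑Prelog) ketoreductase (NADPH‑dependent alcohol dehydrogenase, Lactobacillus kefir type, chosen by panel screen), NADP+ (cat.), iPrOH (15% v/v)/K‑phosphate buffer pH 7.0, 1 mM MgSO4, 30 °C
Reagents that add atoms: none
Why: Ketoreductase‑catalysed asymmetric carbonyl reduction delivers the NADPH hydride to the si face of the prochiral heteroaryl ketone, setting the only stereocentre as R, with isopropanol regenerating the cofactor.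

**Step 3**
Reactants: 6 (R)‑1‑(4‑bromofuran‑3‑yl)butan‑1‑ol
Product: 7 (R)‑[1‑(4‑bromofuran‑3‑yl)butoxy](tert‑butyl)dimethylsilane
Conditions: TBSCl (1.2 equiv), imidazole (2.5 equiv), DMF, rt
Reagents that add atoms: tert‑butyldimethylsilyl chloride CC(C)(C)[Si](C)(C)Cl
Why: Standard O‑silylation (Corey TBS protection) does not touch the C–O bond of the stereocentre and gives a base‑stable, poorly coordinating ether for the lithiation.

**Step 4**
Reactants: 7 (R)‑[1‑(4‑bromofuran‑3‑yl)butoxy](tert‑butyl)dimethylsilane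
Product: 9 (R)‑[1‑(4‑bromo‑5‑methylfuran‑3‑yl)butoxy](tert‑butyl)dimethylsilane, via 3‑bromo‑2‑furyllithium 8 (not isolated)
Conditions: LDA (1.1 equiv), THF, −78 °C, 45 min; MeI (1.5 equiv), −78 → 0 °C
Reagents that add atoms: iodomethane CI
Why: Bromine‑directed deprotonation (directed metalation, as for 3‑bromofuran → 3‑bromo‑2‑lithiofuran) removes the most acidic α‑H, flanked by O and C–Br, and the furyllithium is alkylated by MeI; −78 °C suppresses halogen dance.

**Step 5**
Reactants: 9 (R)‑[1‑(4‑bromo‑5‑methylfuran‑3‑yl)butoxy](tert‑butyl)dimethylsilane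
Product: 10 (R)‑1‑(4‑bromo‑5‑methylfuran‑3‑yl)butan‑1‑ol
Conditions: TBAF (1.2 equiv), THF, 0 °C → rt; aqueous work‑up
Reagents that add atoms: none
Why: Fluoride‑mediated desilylation cleaves only the Si–O bond, so the configuration is retained and the bromofuran is untouched.

**Step 6**
Reactants: 10 (R)‑1‑(4‑bromo‑5‑methylfuran‑3‑yl)butan‑1‑ol
Product: 11 (R)‑1‑(4‑bromo‑5‑methylfuran‑3‑yl)butyl acetate
Conditions: Ac2O (1.5 equiv), pyridine, DMAP (cat.), CH2Cl2, 0 °C → rt
Reagents that add atoms: acetic anhydride CC(=O)OC(C)=O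
Why: DMAP‑catalysed O‑acylation installs the target's acetate under non‑acidic conditions with retention at the 3‑furyl carbinol.

**Step 7**
Reactants: 11 (R)‑1‑(4‑bromo‑5‑methylfuran‑3‑yl)butyl acetate
Product: 13 (1R)‑1‑(4‑bromo‑5‑hydroxy‑5‑methyl‑2‑oxo‑2,5‑dihydrofuran‑3‑yl)butyl acetate, via furan endoperoxide 12 (not isolated)
Conditions: O2, hν (visible), TPP (1 mol%), iPr2NEt (2 equiv), CH2Cl2, −78 °C → rt
Reagents that add atoms: dioxygen O=O
Why: Singlet‑oxygen [4+2] cycloaddition followed by base‑induced Kornblum–DeLaMare fragmentation removes the only bridgehead H (former furan C5–H), so the lactone C=O forms next to the side‑chain carbon and the methyl lactol carbon next to C–Br.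

**Step 8**
Reactants: 13 (1R)‑1‑(4‑bromo‑5‑hydroxy‑5‑methyl‑2‑oxo‑2,5‑dihydrofuran‑3‑yl)butyl acetate
Product: 14 (R)‑1‑(4‑bromo‑5‑methylidene‑2‑oxo‑2,5‑dihydrofuran‑3‑yl)butyl acetate
Conditions: P2O5 (3 equiv), CH2Cl2, 0 °C → reflux, 1–2 h; filter through short SiO2, add BHT, use directly
Reagents that add atoms: none
Why: Acid‑mediated dehydration (E1 through the ring‑oxygen‑stabilised cation) of the tertiary lactol gives the exocyclic enol lactone, the usual dehydration in fimbrolide chemistry, while the acetate on the electron‑poor ring does not ionise.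

**Step 9**
Reactants: 14 (R)‑1‑(4‑bromo‑5‑methylidene‑2‑oxo‑2,5‑dihydrofuran‑3‑yl)butyl acetate
Product: 16 (R)‑1‑[(5Z)‑4‑bromo‑5‑(bromomethylidene)‑2‑oxo‑2,5‑dihydrofuran‑3‑yl]butyl acetate, via 5‑bromo‑5‑(bromomethyl) lactone 15 (not isolated)
Conditions: Br2 (1.05 equiv), CH2Cl2, 0 °C, dark; then Et3N (1.2 equiv), 0 °C → rt
Reagents that add atoms: bromine BrBr
Why: Electrophilic bromine addition to the exocyclic enol‑ester alkene, then dehydrobromination (loss of the labile tertiary α‑bromo‑ether bromide and a CH2Br proton), gives the bromomethylidene lactone; the tetrasubstituted electron‑poor ring alkene does not add Br2.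

**Step 10**
Reactants: 16 (R)‑1‑[(5Z)‑4‑bromo‑5‑(bromomethylidene)‑2‑oxo‑2,5‑dihydrofuran‑3‑yl]butyl acetate
Product: 18 (R)‑1‑[4‑bromo‑5‑(dibromomethylidene)‑2‑oxo‑2,5‑dihydrofuran‑3‑yl]butyl acetate, via 5‑bromo‑5‑(dibromomethyl) lactone 17 (not isolated)
Conditions: Br2 (1.1 equiv), CH2Cl2, rt, dark; then Et3N (1.2 equiv), 0 °C
Reagents that add atoms: bromine BrBr
Why: A second bromine addition/dehydrobromination cycle converts the bromomethylidene into the dibromomethylidene group (geometry of 16 is irrelevant), and Et3N at 0 °C does not epimerise the non‑acidic acetoxy‑bearing stereocentre.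

**Compound list**
1 | 3,4‑dibromofuran | Brc1cocc1Br | starting material
2 | N‑methoxy‑N‑methylbutanamide | CCCC(=O)N(C)OC | starting material
3 | 4‑bromo‑3‑furyllithium | [Li]c1cocc1Br | intermediate (not isolated)
4 | lithium 1‑(4‑bromofuran‑3‑yl)‑1‑[methoxy(methyl)amino]butan‑1‑olate | CCCC(O[Li])(N(C)OC)c1cocc1Br | intermediate (not isolated)
5 | 1‑(4‑bromofuran‑3‑yl)butan‑1‑one | CCCC(=O)c1cocc1Br | intermediate
6 | (R)‑1‑(4‑bromofuran‑3‑yl)butan‑1‑ol | CCC[C@@H](O)c1cocc1Br | intermediate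
7 | (R)‑[1‑(4‑bromofuran‑3‑yl)butoxy](tert‑butyl)dimethylsilane | CCC[C@@H](O[Si](C)(C)C(C)(C)C)c1cocc1Br | intermediate
8 | {3‑bromo‑4‑[(R)‑1‑(tert‑butyldimethylsilyloxy)butyl]furan‑2‑yl}lithium | CCC[C@@H](O[Si](C)(C)C(C)(C)C)c1coc([Li])c1Br | intermediate (not isolated)
9 | (R)‑[1‑(4‑bromo‑5‑methylfuran‑3‑yl)butoxy](tert‑butyl)dimethylsilane | CCC[C@@H](O[Si](C)(C)C(C)(C)C)c1coc(C)c1Br | intermediate
10 | (R)‑1‑(4‑bromo‑5‑methylfuran‑3‑yl)butan‑1‑ol | CCC[C@@H](O)c1coc(C)c1Br | intermediate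
11 | (R)‑1‑(4‑bromo‑5‑methylfuran‑3‑yl)butyl acetate | CCC[C@@H](OC(C)=O)c1coc(C)c1Br | intermediate
12 | (1R)‑1‑(6‑bromo‑1‑methyl‑2,3,7‑trioxabicyclo[2.2.1]hept‑5‑en‑5‑yl)butyl acetate (endoperoxide, bridgehead diastereomers) | CCC[C@@H](OC(C)=O)C1=C(Br)C2(C)OOC1O2 | intermediate (not isolated)
13 | (1R)‑1‑(4‑bromo‑5‑hydroxy‑5‑methyl‑2‑oxo‑2,5‑dihydrofuran‑3‑yl)butyl acetate (C5 epimers) | CCC[C@@H](OC(C)=O)C1=C(Br)C(C)(O)OC1=O | intermediate
14 | (R)‑1‑(4‑bromo‑5‑methylidene‑2‑oxo‑2,5‑dihydrofuran‑3‑yl)butyl acetate | CCC[C@@H](OC(C)=O)C1=C(Br)C(=C)OC1=O | intermediate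
15 | (1R)‑1‑[4,5‑dibromo‑5‑(bromomethyl)‑2‑oxo‑2,5‑dihydrofuran‑3‑yl]butyl acetate (C5 epimers) | CCC[C@@H](OC(C)=O)C1=C(Br)C(Br)(CBr)OC1=O | intermediate (not isolated)
16 | (R)‑1‑[(5Z)‑4‑bromo‑5‑(bromomethylidene)‑2‑oxo‑2,5‑dihydrofuran‑3‑yl]butyl acetate (Z major, E/Z mixture usable) | CCC[C@@H](OC(C)=O)C1=C(Br)/C(=C/Br)OC1=O | intermediate
17 | (1R)‑1‑[4,5‑dibromo‑5‑(dibromomethyl)‑2‑oxo‑2,5‑dihydrofuran‑3‑yl]butyl acetate (C5 epimers) | CCC[C@@H](OC(C)=O)C1=C(Br)C(Br)(C(Br)Br)OC1=O | intermediate (not isolated)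
18 | (R)‑1‑[4‑bromo‑5‑(dibromomethylidene)‑2‑oxo‑2,5‑dihydrofuran‑3‑yl]butyl acetate (CNP0230107.1) | CCC[C@@H](OC(C)=O)C1=C(Br)C(=C(Br)Br)OC1=O | target

**Totals**
Total step count: 10. Longest linear sequence: 10 steps (1 → 18; 2 is purchased).

**Three steps most likely to fail, with fallbacks**

Step 4 (regiocontrol of the lithiation, or halogen dance of the bromofuryllithium). The fallback sets out from 1 and comes back to the route at 10, introducing the methyl group before the side chain. Compound 1 is deprotonated with LDA (THF, −78 °C) to 3,4‑dibromo‑2‑furyllithium F1 and quenched with MeI to give 3,4‑dibromo‑2‑methylfuran F2. n‑BuLi (Et2O, −78 °C) then exchanges the less hindered bromine remote from the methyl group to give 4‑bromo‑5‑methyl‑3‑furyllithium F3. F3 adds to 2 to give the lithium hemiaminal adduct F4, which on NH4Cl quench releases 1‑(4‑bromo‑5‑methylfuran‑3‑yl)butan‑1‑one F5. The same ketoreductase/isopropanol system reduces F5 to 10, so the silyl ether detour (7–9) is not needed.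

Step 8 (incomplete acid dehydration, or polymerisation of the methylidene lactone). The fallback sets out from 13 and comes back at 14, replacing acid dehydration by activation and base elimination. Compound 13 is treated with SOCl2 and catalytic DMF (CH2Cl2, 0 °C → rt) to give the pseudo‑acid chloride (1R)‑1‑(4‑bromo‑5‑chloro‑5‑methyl‑2‑oxo‑2,5‑dihydrofuran‑3‑yl)butyl acetate F6. HCl is then eliminated with Et3N at 0 °C to give 14, which is taken straight into step 9.

Step 10 (sluggish bromine addition to the deactivated bromomethylidene, or amine attack on the electrophilic tribromide). The fallback sets out from 13 and comes back at 18, halogenating before the exocyclic alkene exists. Through its open keto‑acid tautomer, 13 is brominated at the methyl group with Br2 (2.2 equiv) and catalytic HBr in CHCl3/AcOH (rt → 40 °C). This passes through (1R)‑1‑[4‑bromo‑5‑(bromomethyl)‑5‑hydroxy‑2‑oxo‑2,5‑dihydrofuran‑3‑yl]butyl acetate F7 to (1R)‑1‑[4‑bromo‑5‑(dibromomethyl)‑5‑hydroxy‑2‑oxo‑2,5‑dihydrofuran‑3‑yl]butyl acetate F8. F8 is dehydrated with P2O5 in CH2Cl2 to give 18 without any amine base.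

**Further compounds**
F1 | step 4 | 3,4‑dibromo‑2‑furyllithium | [Li]c1occ(Br)c1Br
F2 | step 4 | 3,4‑dibromo‑2‑methylfuran | Cc1occ(Br)c1Br
F3 | step 4 | 4‑bromo‑5‑methyl‑3‑furyllithium | Cc1occ([Li])c1Br
F4 | step 4 | lithium 1‑(4‑bromo‑5‑methylfuran‑3‑yl)‑1‑[methoxy(methyl)amino]butan‑1‑olate | CCCC(O[Li])(N(C)OC)c1coc(C)c1Br
F5 | step 4 | 1‑(4‑bromo‑5‑methylfuran‑3‑yl)butan‑1‑one | CCCC(=O)c1coc(C)c1Br
F6 | step 8 | (1R)‑1‑(4‑bromo‑5‑chloro‑5‑methyl‑2‑oxo‑2,5‑dihydrofuran‑3‑yl)butyl acetate | CCC[C@@H](OC(C)=O)C1=C(Br)C(C)(Cl)OC1=O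
F7 | step 10 | (1R)‑1‑[4‑bromo‑5‑(bromomethyl)‑5‑hydroxy‑2‑oxo‑2,5‑dihydrofuran‑3‑yl]butyl acetate | CCC[C@@H](OC(C)=O)C1=C(Br)C(O)(CBr)OC1=O
F8 | step 10 | (1R)‑1‑[4‑bromo‑5‑(dibromomethyl)‑5‑hydroxy‑2‑oxo‑2,5‑dihydrofuran‑3‑yl]butyl acetate | CCC[C@@H](OC(C)=O)C1=C(Br)C(O)(C(Br)Br)OC1=O
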